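How much solid do I weigh in?

| flask | solid substrate | remark | time |
|---|---|---|---|
| cedar | 0.040 M | run made earlier |  |
| maple | 0.74 M | run made earlier |  |
| beta | 0.060 M |  | 20 h |
| gamma | 0.12 M |  | 20 h |
| delta | 0.25 M |  | 20 h |
| alpha | 0.50 M |  | 20 h |
| theta | 1.0 M |  | 20 h |

| run | time / h | ring / % | solid substrate / % |
|---|---|---|---|
| cedar | 2.50 | 7.9 | 0 |
| cedar | 8.00 | 32.1 | 0 |
| cedar | 12.0 | 45.4 | 1.5 |
| cedar | 20.0 | 60.7 | 2.2 |
| maple | 5.00 | 2.7 | 86.1 |
| maple | 10.0 | 6.6 | 76.3 |
| maple | 15.0 | 11.0 | 66.8 |
| maple | 20.0 | 14.7 | 56.9 |

(standard deviation of a reading: 1 percentage point)

- percent here means solid substrate units held: one open dimer or idle adduct counts as two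
- what is said of ring includes idle adduct
- solid substrate is a solid; its amount is given per volume of the solution
- what was read earlier has a scatter of 1 percentage point, one standard deviation
- steps thought possible: 2 starting material -> open dimer; solid substrate <-> starting material; starting material + ring <-> idle adduct; starting material -> ring
- at the start none of the solid substrate is in solution
- in an amount of ring, one idle adduct counts as one ring
- the concentration of ring that is asked is that of its free form alone
- "hardly changes" means that all values lie within two and a half points (for a concentration: within two and a half percent of the largest)

* [ring] (only what is free in solution) at the end for beta, gamma, delta, alpha, theta, in this order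
* the shape of the row from first to last (rises, then falls / rises all the way / falls, then rises / falls all the way / hardly changes)

Solid substrate dissolves into starting material, which goes on to ring or open dimer, or binds ring as idle adduct. The maple flask still holds 56.9 % of its charge as solid at 20.0 h, and from 5.00 h on it loses a steady 0.0144 M h⁻¹. I therefore take dissolving as zero order in solid: while solid stands, the loss per hour does not depend on how much lies there.

That gives one number to weigh against, the dissolved reach D, the solid substrate lost from maple by 20.0 h: 0.319 M. It is a reading and carries the scatter of 1 percentage point in the percentage behind it.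

A charge above D should still hold solid at the end, so alpha's 0.50 M and theta's 1.0 M should repeat maple's history. Each should then hold maple's ring, 0.109 M with idle adduct counted, and free ring stands below that by what the adduct binds, which I cannot read from these runs. Delta's 0.25 M lies under D, so I expect its solid to have dissolved by the end. My decision is to leave theta's extra solid in the jar for the next run and charge no more than alpha's amount.

The forecast gives 0.033 M, 0.055 M, 0.096 M, 0.109 M and 0.109 M, with the shape rises all the way: “The row rises, then levels off.”

The flasks give 0.0334 M, 0.0564 M, 0.0805 M, 0.0773 M and 0.0773 M of free ring, and the shape is rises, then falls.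

    2 starting material → open dimer (k = 0.130 L mol⁻¹ h⁻¹)
    solid substrate ⇌ starting material, rate k2*(cs2 - [starting material]) while solid is left; crystals form when [starting material] > cs2 (solubility = 0.400 M, k = 0.0520 h⁻¹)
    starting material + ring ⇌ idle adduct, settled at all times (K = 3.10 L mol⁻¹)
    starting material → ring (k = 0.0570 h⁻¹)

Alpha still holds 36.5 % of its charge as solid at 20.0 h, so it has lost 0.318 M, which matches D. Theta, with twice alpha's charge, ends at the same free ring. It keeps 68.2 % of its charge as solid and has lost 0.318 M.

(The earlier runs and the new flask were computed with constants of no real substance, noise included.)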